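The 4-quinolone is read as a latent Camps precursor: N1–C2 of the pyridone ring is an anilide bond and C3–C4(=O) an ortho-acetyl group. C2 thereby becomes an amide carbonyl, and side-chain carbons C1′ and C2′ become the α- and β-carbons of an acrylamide. Everything therefore rests on the C2′–C3′ disconnection, which exploits the β-relationship of C2′ to C2. In one operation a silyl-radical photoredox Giese addition joins the primary radical from 11-bromo-2-methylundecan-2-ol to N-(2-acetylphenyl)acrylamide, with the OH, NH and ketone unprotected. The precursor is an open-chain acrylanilide carrying no heterocycle; Camps closure follows.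

Key step: step 3

Remark on the chemistry: the carbinol carbon bears two identical methyl groups and there is no stereogenic double bond. The target is therefore achiral and no enantiocontrol is needed. It is drawn as the 4(1H)-quinolone tautomer.

Step 1
Reactants: 1 methyl 10-bromodecanoate
Product: 3 11-bromo-2-methylundecan-2-ol, via 11-bromoundecan-2-one 2 (not isolated)
Conditions: MeMgBr (2.5 equiv), THF, 0 °C to rt; then sat. aq. NH4Cl
Reagents that add atoms: methylmagnesium bromide, C[Mg]Br
Why: Double Grignard addition to an ester: the first addition collapses to ketone 2, which is more electrophilic than 1 and takes up the second methyl at once, while an unactivated primary alkyl bromide is inert to MeMgBr at 0 °C without a copper or iron catalyst, and no stereocentre arises because the two new substituents are identical.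

Step 2
Reactants: 4 2′-aminoacetophenone; 5 acryloyl chloride
Product: 6 N-(2-acetylphenyl)prop-2-enamide
Conditions: K2CO3 (1.5 equiv), BHT (trace), THF, 0 °C to rt
Reagents that add atoms: none
Why: Nucleophilic acyl substitution (amide formation from an acid chloride): the acid chloride is reactive enough for the hydrogen-bonded, weakly nucleophilic aniline, attack at the acyl carbon is much faster than aza-Michael addition at 0 °C, and the solid carbonate only removes HCl.

Step 3
Reactants: 3 11-bromo-2-methylundecan-2-ol (1.5 equiv); 6 N-(2-acetylphenyl)prop-2-enamide (1.0 equiv)
Product: 9 N-(2-acetylphenyl)-13-hydroxy-13-methyltetradecanamide, via 10-hydroxy-10-methylundecyl radical 7 (not isolated), via alpha-carbamoyl adduct radical 8 (not isolated)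
Conditions: (TMS)3SiH (1.5 equiv), [Ir(dF(CF3)ppy)2(dtbbpy)]PF6 (1 mol %), Na2CO3 (2 equiv), degassed MeOH, 450 nm LEDs, rt
Reagents that add atoms: none
Why: The photoexcited iridium complex starts a silyl-radical process in which (TMS)3Si• abstracts bromine from 3 (strong Si–Br bond) to give the nucleophilic primary radical 7, which adds to the unsubstituted β-carbon of acrylamide 6, and the electrophilic radical 8 is then quenched by polarity-matched hydrogen transfer from (TMS)3SiH or by reduction and protonation in MeOH. The closest known reaction type is the silyl-mediated photoredox Giese reaction of unactivated alkyl bromides with acrylates and acrylamides. No ring is closed and no stereocentre is created. The step needs cross-selectivity, that is addition of 7 to 6 faster than its reduction and quenching of 8 faster than telomerisation; the alternation nucleophilic radical / electron-poor alkene / hydridic silane secures this, and the excess of 3 keeps the silyl radical on bromine abstraction rather than on addition to 6. Regioselectivity for the terminal carbon follows from the unhindered CH2 terminus and from stabilisation of 8 by the amide carbonyl. Oxindole-type attack of 8 on the arene is disfavoured because the N–H···O=C(acetyl) hydrogen bond holds the secondary anilide in the trans amide geometry, and the neutral radical conditions leave the tertiary OH, the N–H and the aryl ketone untouched.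

Step 4
Reactants: 9 N-(2-acetylphenyl)-13-hydroxy-13-methyltetradecanamide
Product: 11 2-(12-hydroxy-12-methyltridecyl)quinolin-4(1H)-one, via cyclic aldol-type adduct 10 (not isolated)
Conditions: NaOH (3 equiv, powdered), 1,4-dioxane, 110 °C; then 1 M HCl to pH 7
Reagents that add atoms: none
Why: Camps quinolone synthesis: hydroxide generates the methyl-ketone enolate, which attacks the amide carbonyl in a favoured 6-(enolendo)-exo-trig closure to adduct 10, and irreversible loss of water gives the aromatic-stabilised vinylogous amide, the strong base in dioxane favouring this mode over closure from the less acidic amide α-methylene, while the tertiary alcohol is inert to base.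

Compound list
1 | methyl 10-bromodecanoate | COC(=O)CCCCCCCCCBr | starting material
2 | 11-bromoundecan-2-one (not isolated) | CC(=O)CCCCCCCCCBr | intermediate
3 | 11-bromo-2-methylundecan-2-ol | CC(C)(O)CCCCCCCCCBr | intermediate
4 | 2′-aminoacetophenone, 1-(2-aminophenyl)ethan-1-one | CC(=O)c1ccccc1N | starting material
5 | acryloyl chloride | C=CC(=O)Cl | starting material
6 | N-(2-acetylphenyl)prop-2-enamide | C=CC(=O)Nc1ccccc1C(C)=O | intermediate
7 | 10-hydroxy-10-methylundecyl radical (not isolated) | [CH2]CCCCCCCCC(C)(C)O | intermediate
8 | 1-[(2-acetylphenyl)amino]-13-hydroxy-13-methyl-1-oxotetradecan-2-yl radical (not isolated) | CC(C)(O)CCCCCCCCCC[CH]C(=O)Nc1ccccc1C(C)=O | intermediate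
9 | N-(2-acetylphenyl)-13-hydroxy-13-methyltetradecanamide | CC(C)(O)CCCCCCCCCCCC(=O)Nc1ccccc1C(C)=O | intermediate
10 | 2-hydroxy-2-(12-hydroxy-12-methyltridecyl)-2,3-dihydroquinolin-4(1H)-one (racemic, transient, not isolated) | CC(C)(O)CCCCCCCCCCCC1(O)CC(=O)c2ccccc2N1 | intermediate
11 | 2-(12-hydroxy-12-methyltridecyl)quinolin-4(1H)-one (achiral) | CC(C)(O)CCCCCCCCCCCc1cc(=O)c2ccccc2[nH]1 | target

Total step count: 4
Longest linear sequence: 3 steps (steps 1, 3, 4, or equally steps 2, 3, 4)

Steps most likely to fail

Step 3. Three processes may compete with the coupling: premature hydrogen transfer to the alkyl radical, addition of the silyl radical to the acrylamide, and telomerisation of the adduct radical. The fallback sets out from 4 and comes back at 9, and it makes the same carbon–carbon link by a non-radical route. Compound 4 is acylated with but-3-enoyl chloride (K2CO3, THF, 0 °C) to N-(2-acetylphenyl)but-3-enamide F1. Commercial methyl undec-10-enoate and MeMgBr (THF, 0 °C) give 2-methyldodec-11-en-2-ol F2. Olefin cross-metathesis of F1 with excess F2 (Hoveyda–Grubbs II catalyst, 1,4-benzoquinone, CH2Cl2, 40 °C) forms the link as a double bond in (E)-N-(2-acetylphenyl)-13-hydroxy-13-methyltetradec-3-enamide F3. Hydrogenation (H2, 1 atm, Pd/C, EtOAc) then gives 9.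

Step 4. Deprotonation at the amide α-methylene may lead to ring closure in the other aldol sense, towards a 2-quinolone, and hydroxide may cleave the amide at 110 °C. The fallback sets out from 6 and comes back at 11, with the order of ring closure and coupling inverted. The amide of 6 has no sp3 α-hydrogen, so it can close in one sense only. It is cyclised (t-BuOK, t-BuOH, BHT, 80 °C) to 2-ethenylquinolin-4(1H)-one F4. The silyl-mediated Giese addition of 3 (conditions of step 3) to the vinyl terminus of F4, a vinylogous acceptor through C2=C3–C4=O, gives 11 directly.

Step 2. The acryloyl unit may polymerise, and the aniline may add in aza-Michael fashion to the reagent or to the product during acylation. The fallback sets out from 4 and comes back at 6. Compound 4 is acylated with 3-chloropropanoyl chloride (K2CO3, THF, 0 °C) to N-(2-acetylphenyl)-3-chloropropanamide F5, a masked acrylamide that cannot polymerise. Base-induced loss of HCl (K2CO3, MeCN, 60 °C) then unveils 6.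

Further compounds
F1 | step 3 | N-(2-acetylphenyl)but-3-enamide | C=CCC(=O)Nc1ccccc1C(C)=O
F2 | step 3 | 2-methyldodec-11-en-2-ol | C=CCCCCCCCCC(C)(C)O
F3 | step 3 | (E)-N-(2-acetylphenyl)-13-hydroxy-13-methyltetradec-3-enamide | CC(C)(O)CCCCCCCC/C=C/CC(=O)Nc1ccccc1C(C)=O
F4 | step 4 | 2-ethenylquinolin-4(1H)-one | C=Cc1cc(=O)c2ccccc2[nH]1
F5 | step 2 | N-(2-acetylphenyl)-3-chloropropanamide | CC(=O)c1ccccc1NC(=O)CCCl
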